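**Retrosynthetic overview**
- The target is three phloroglucinol rings joined by two CH2 bridges; it is reached by hydrogenolysis of seven benzyl ethers after one triple Friedel–Crafts butyrylation at the single free CH of rings A, B and C.
- The strategy rests on ring B, a hexasubstituted phloroglucinol (C1 butyryl, C2/C4/C6 OH, C3–CH2–ring A, C5–CH2–ring C). Its alternating O pattern maps onto a 3-benzyloxycyclobutenone (carrying the ring C bridge) and a siloxyalkyne (carrying the ring A bridge).
- Ring B is formed last, by thermal benzannulation: the [2+2] makes C2–C3 and C4–C5, and a 6π closure makes C1–C2.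
- Rings A and C both come from 2-methylphloroglucinol through one aldehyde; the formyl group steers the O-methyl/O-benzyl pattern and then becomes the bridge CH2 by acetylide addition and ionic deoxygenation, so no trialkoxybenzyl halide is needed.
- Ring order: rings A and C (present from the start), the four-membered ring (ketene [2+2]), then ring B.

Key step: step 16

Remark: the target has no stereocentre; the carbinol centres of 8 and 19 and the quaternary centre of 26 form as racemates and are removed again. Ketene is taken as a gas from a laboratory generator (acetone pyrolysis).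

**Route**

Step 1
Reactants: 1 2-methylbenzene-1,3,5-triol
Product: 3 2,4,6-trihydroxy-3-methylbenzaldehyde, via iminium chloride 2 (not isolated)
Conditions: POCl3, DMF, EtOAc, 0 °C to rt; then H2O, 60 °C
Reagents that add atoms: N,N-dimethylformamide (CN(C)C=O); water (O)
Why: Vilsmeier–Haack formylation of a phloroglucinol; the two free ring CH are equivalent, and the precipitating iminium salt should stop a second formylation.

Step 2
Reactants: 3 2,4,6-trihydroxy-3-methylbenzaldehyde; 4 benzyl bromide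
Product: 5 4,6-bis(benzyloxy)-2-hydroxy-3-methylbenzaldehyde
Conditions: BnBr (2.05 equiv in all), K2CO3 (2.1 equiv), acetone, 56 °C
Reagents that add atoms: benzyl bromide (BrCc1ccccc1)
Why: double Williamson etherification with two equivalents of benzyl bromide; the para OH is the most acidic and the ortho OH next to ring H follows, while the OH wedged between CHO and CH3 is the most hindered and most strongly hydrogen-bonded and should be left.

Step 3
Reactants: 5 4,6-bis(benzyloxy)-2-hydroxy-3-methylbenzaldehyde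
Product: 6 4,6-bis(benzyloxy)-2-methoxy-3-methylbenzaldehyde
Conditions: MeI, K2CO3, DMF, 50 °C
Reagents that add atoms: iodomethane (CI)
Why: Williamson methylation of the one remaining, chelated phenol under mildly forcing conditions.

Step 4
Reactants: 6 4,6-bis(benzyloxy)-2-methoxy-3-methylbenzaldehyde; 7 ethynyltrimethylsilane
Product: 8 rac-1-[4,6-bis(benzyloxy)-2-methoxy-3-methylphenyl]-3-(trimethylsilyl)prop-2-yn-1-ol
Conditions: 7, n-BuLi, THF, −78 °C; then 6, −78 to 0 °C; H2O quench
Reagents that add atoms: none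
Why: 1,2-addition of a lithium acetylide to an aldehyde; the carbinol centre forms as a racemate and is removed in step 5.

Step 5
Reactants: 8 rac-1-[4,6-bis(benzyloxy)-2-methoxy-3-methylphenyl]-3-(trimethylsilyl)prop-2-yn-1-ol
Product: 9 {3-[4,6-bis(benzyloxy)-2-methoxy-3-methylphenyl]prop-1-yn-1-yl}trimethylsilane
Conditions: Et3SiH (10 equiv), CF3CO2H (3 equiv), CH2Cl2 (0.02 M), −40 to 0 °C
Reagents that add atoms: none
Why: ionic hydrogenation of a benzylic–propargylic alcohol; the trialkoxybenzyl cation forms readily, the silyl-capped alkyne terminus steers hydride to the benzylic carbon, and excess silane at high dilution should outrun Friedel–Crafts capture by a second arene.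

Step 6
Reactants: 9 {3-[4,6-bis(benzyloxy)-2-methoxy-3-methylphenyl]prop-1-yn-1-yl}trimethylsilane
Product: 10 1,5-bis(benzyloxy)-3-methoxy-2-methyl-4-(prop-2-yn-1-yl)benzene
Conditions: K2CO3 (0.2 equiv), MeOH/THF, 0 °C to rt
Reagents that add atoms: none
Why: base-catalysed methanolysis of the C(sp)–Si bond; short contact at low temperature should avoid propargyl-to-allene isomerisation.

Step 7
Reactants: 10 1,5-bis(benzyloxy)-3-methoxy-2-methyl-4-(prop-2-yn-1-yl)benzene
Product: 13 ({3-[4,6-bis(benzyloxy)-2-methoxy-3-methylphenyl]prop-1-yn-1-yl}oxy)tri(propan-2-yl)silane, via lithium acetylide 11 (not isolated), via lithium ynolate 12 (not isolated)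
Conditions: n-BuLi, THF, −78 °C; LiOOt-Bu (from t-BuOOH, LiN(SiMe3)2), −78 to 0 °C; then i-Pr3SiOTf, −78 to 0 °C
Reagents that add atoms: tert-butyl hydroperoxide (CC(C)(C)OO); triisopropylsilyl trifluoromethanesulfonate (CC(C)[Si](OS(=O)(=O)C(F)(F)F)(C(C)C)C(C)C)
Why: Julia oxidation of a lithium acetylide by lithium tert-butyl peroxide to the ynolate, followed by O-silylation, which the bulky silyl triflate favours over C-silylation.

Step 8
Reactants: 13 ({3-[4,6-bis(benzyloxy)-2-methoxy-3-methylphenyl]prop-1-yn-1-yl}oxy)tri(propan-2-yl)silane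
Product: 15 2-{[4,6-bis(benzyloxy)-2-methoxy-3-methylphenyl]methyl}-3-hydroxycyclobut-2-en-1-one, via 3-siloxycyclobutenone 14 (not isolated)
Conditions: ketene (gas, excess), CH2Cl2, −20 to 0 °C; then Bu4NF, AcOH, THF, 0 °C
Reagents that add atoms: ketene (C=C=O)
Why: ketene–ynol ether [2+2] cycloaddition, in which the nucleophilic alkyne carbon β to oxygen attacks the ketene carbonyl carbon; buffered fluoride then cleaves the vinylogous silyl ester to the enol of the cyclobutane-1,3-dione.

Step 9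
Reactants: 15 2-{[4,6-bis(benzyloxy)-2-methoxy-3-methylphenyl]methyl}-3-hydroxycyclobut-2-en-1-one
Product: 16 3-(benzyloxy)-2-{[4,6-bis(benzyloxy)-2-methoxy-3-methylphenyl]methyl}cyclobut-2-en-1-one
Conditions: BnOH, PPh3, DIAD, THF, 0 °C to rt
Reagents that add atoms: benzyl alcohol (OCc1ccccc1)
Why: Mitsunobu O-alkylation of an acidic vinylogous acid under neutral conditions; the two oxygens of the enolate are equivalent, so a single enol ether should form.

Step 10
Reactants: 3 2,4,6-trihydroxy-3-methylbenzaldehyde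
Product: 17 2,6-dihydroxy-4-methoxy-3-methylbenzaldehyde
Conditions: Me2SO4 (1.0 equiv), K2CO3 (1.0 equiv), acetone, rt
Reagents that add atoms: dimethyl sulfate (COS(=O)(=O)OC)
Why: selective Williamson methylation with one equivalent of the methylating agent; the para OH is the most acidic and is not chelated, whereas the ortho OH groups are held back by hydrogen bonding to the formyl oxygen and by their flanking substituents.

Step 11
Reactants: 17 2,6-dihydroxy-4-methoxy-3-methylbenzaldehyde; 4 benzyl bromide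
Product: 18 2,6-bis(benzyloxy)-4-methoxy-3-methylbenzaldehyde
Conditions: BnBr (2.5 equiv in all), K2CO3 (3 equiv), Bu4NI (cat.), DMF, 60 °C
Reagents that add atoms: benzyl bromide (BrCc1ccccc1)
Why: exhaustive Williamson benzylation of the two ortho phenols under forcing conditions; both benzyl groups come from benzyl bromide.

Step 12
Reactants: 18 2,6-bis(benzyloxy)-4-methoxy-3-methylbenzaldehyde; 7 ethynyltrimethylsilane
Product: 19 rac-1-[2,6-bis(benzyloxy)-4-methoxy-3-methylphenyl]-3-(trimethylsilyl)prop-2-yn-1-ol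
Conditions: 7, n-BuLi, THF, −78 °C; then 18, −78 to 0 °C; H2O quench
Reagents that add atoms: none
Why: 1,2-addition of a lithium acetylide to the hindered aldehyde; the racemic carbinol centre is removed in step 13.

Step 13
Reactants: 19 rac-1-[2,6-bis(benzyloxy)-4-methoxy-3-methylphenyl]-3-(trimethylsilyl)prop-2-yn-1-ol
Product: 20 {3-[2,6-bis(benzyloxy)-4-methoxy-3-methylphenyl]prop-1-yn-1-yl}trimethylsilane
Conditions: Et3SiH (10 equiv), CF3CO2H (3 equiv), CH2Cl2 (0.02 M), −40 to 0 °C
Reagents that add atoms: none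
Why: ionic hydrogenation of the benzylic–propargylic alcohol, as in step 5, with hydride delivered to the benzylic carbon of the stabilised cation.

Step 14
Reactants: 20 {3-[2,6-bis(benzyloxy)-4-methoxy-3-methylphenyl]prop-1-yn-1-yl}trimethylsilane
Product: 21 1,3-bis(benzyloxy)-5-methoxy-4-methyl-2-(prop-2-yn-1-yl)benzene
Conditions: K2CO3 (0.2 equiv), MeOH/THF, 0 °C to rt
Reagents that add atoms: none
Why: base-catalysed methanolysis of the alkynyl–silicon bond.

Step 15
Reactants: 21 1,3-bis(benzyloxy)-5-methoxy-4-methyl-2-(prop-2-yn-1-yl)benzene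
Product: 24 ({3-[2,6-bis(benzyloxy)-4-methoxy-3-methylphenyl]prop-1-yn-1-yl}oxy)tri(propan-2-yl)silane, via lithium acetylide 22 (not isolated), via lithium ynolate 23 (not isolated)
Conditions: n-BuLi, THF, −78 °C; LiOOt-Bu (from t-BuOOH, LiN(SiMe3)2), −78 to 0 °C; then i-Pr3SiOTf, −78 to 0 °C
Reagents that add atoms: tert-butyl hydroperoxide (CC(C)(C)OO); triisopropylsilyl trifluoromethanesulfonate (CC(C)[Si](OS(=O)(=O)C(F)(F)F)(C(C)C)C(C)C)
Why: Julia acetylide oxidation to the ynolate and O-silylation with the bulky silyl triflate, as in step 7.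

Step 16
Reactants: 24 ({3-[2,6-bis(benzyloxy)-4-methoxy-3-methylphenyl]prop-1-yn-1-yl}oxy)tri(propan-2-yl)silane; 16 3-(benzyloxy)-2-{[4,6-bis(benzyloxy)-2-methoxy-3-methylphenyl]methyl}cyclobut-2-en-1-one
Product: 29 5-(benzyloxy)-4-{[4,6-bis(benzyloxy)-2-methoxy-3-methylphenyl]methyl}-2-{[2,6-bis(benzyloxy)-4-methoxy-3-methylphenyl]methyl}-3-{[tri(propan-2-yl)silyl]oxy}phenol, via vinylketene 25 (not isolated), via 4-vinylcyclobutenone 26 (not isolated), via dienylketene 27 (not isolated), via cyclohexa-2,4-dienone 28 (not isolated)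
Conditions: toluene (0.5 M), 80 °C then 120 °C, sealed tube, argon
Reagents that add atoms: none
Why: Heating opens cyclobutenone 16 by 4π electrocyclic cleavage to the 3-benzyloxy vinylketene 25, which undergoes [2+2] cycloaddition with siloxyalkyne 24 to form the C2–C3 and C4–C5 bonds of ring B in 26. A second 4π opening gives dienylketene 27, ring B closes by 6π electrocyclisation (C1–C2) to dienone 28, and tautomerisation gives phenol 29. The closest known reaction is the Danheiser benzannulation of cyclobutenones with siloxyalkynes; here the 3-alkoxy group supplies the third ring oxygen, so a phloroglucinol results in place of a resorcinol. No stereocentre is created, and the quaternary centre of 26 is lost on ring opening. The step needs regioselectivity in the ketene–alkyne [2+2], and the polarisation of the siloxyalkyne secures it: the carbon β to oxygen, bearing the ring A benzyl group, bonds to the ketene carbonyl carbon, which places the bridges on C3 and C5 and leaves C1 as CH. No acid or base is present, so the electron-rich outer rings, the benzyl ethers and both bridges should be untouched.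

Step 17
Reactants: 29 the ring B phenol from step 16; 4 benzyl bromide
Product: 31 1,3,5-tris(benzyloxy)-2-{[2,6-bis(benzyloxy)-4-methoxy-3-methylphenyl]methyl}-4-{[4,6-bis(benzyloxy)-2-methoxy-3-methylphenyl]methyl}benzene, via benzyl ether silyl ether 30 (not isolated)
Conditions: BnBr (3 equiv in all), Cs2CO3, DMF, rt; then CsF, 60 °C
Reagents that add atoms: benzyl bromide (BrCc1ccccc1)
Why: Williamson benzylation of the free phenol with a first equivalent of benzyl bromide, then fluoride cleavage of the aryl silyl ether and in situ benzylation of the phenoxide with a second; unmasking one oxygen at a time keeps ring B from carrying two phenoxides, which limits C-benzylation.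

Step 18
Reactants: 31 the heptabenzyl tris-arene from step 17
Product: 32 1-[2,4,6-tris(benzyloxy)-3-{[2,6-bis(benzyloxy)-3-butanoyl-4-methoxy-5-methylphenyl]methyl}-5-{[4,6-bis(benzyloxy)-5-butanoyl-2-methoxy-3-methylphenyl]methyl}phenyl]butan-1-one
Conditions: n-PrCO2H (6 equiv), (CF3CO)2O (6 equiv), CH2Cl2, 0 °C to rt
Reagents that add atoms: butanoic acid (CCCC(=O)O)
Why: threefold Friedel–Crafts acylation by the mixed butanoic trifluoroacetic anhydride, one butanoyl group per ring; each ring has exactly one free CH, flanked by two alkoxy groups and para to a third, and the absence of a Lewis acid should spare the ring A methyl ether ortho to the new ketone.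

Step 19
Reactants: 32 the tris-butanoyl heptabenzyl ether from step 18
Product: 33 CNP0171986.0, 1-[2,4,6-trihydroxy-3-{[2,6-dihydroxy-3-butanoyl-4-methoxy-5-methylphenyl]methyl}-5-{[4,6-dihydroxy-5-butanoyl-2-methoxy-3-methylphenyl]methyl}phenyl]butan-1-one
Conditions: H2 (1 atm), 10% Pd/C, EtOAc/MeOH, rt
Reagents that add atoms: none
Why: hydrogenolysis of seven aryl benzyl ethers; the hindered, chelated aryl ketones, the two methyl ethers and the diarylmethane bridges should survive.

**Compound list**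

1 | 2-methylbenzene-1,3,5-triol | Cc1c(O)cc(O)cc1O | starting material
2 | [(2,4,6-trihydroxy-3-methylphenyl)methylidene]dimethylammonium chloride | Cc1c(O)cc(O)c(C=[N+](C)C)c1O.[Cl-] | intermediate
3 | 2,4,6-trihydroxy-3-methylbenzaldehyde | Cc1c(O)cc(O)c(C=O)c1O | intermediate
4 | benzyl bromide | BrCc1ccccc1 | starting material
5 | 4,6-bis(benzyloxy)-2-hydroxy-3-methylbenzaldehyde | Cc1c(O)c(C=O)c(OCc2ccccc2)cc1OCc1ccccc1 | intermediate
6 | 4,6-bis(benzyloxy)-2-methoxy-3-methylbenzaldehyde | COc1c(C)c(OCc2ccccc2)cc(OCc2ccccc2)c1C=O | intermediate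
7 | ethynyltrimethylsilane | C#C[Si](C)(C)C | starting material
8 | rac-1-[4,6-bis(benzyloxy)-2-methoxy-3-methylphenyl]-3-(trimethylsilyl)prop-2-yn-1-ol | COc1c(C)c(OCc2ccccc2)cc(OCc2ccccc2)c1C(O)C#C[Si](C)(C)C | intermediate
9 | {3-[4,6-bis(benzyloxy)-2-methoxy-3-methylphenyl]prop-1-yn-1-yl}trimethylsilane | COc1c(C)c(OCc2ccccc2)cc(OCc2ccccc2)c1CC#C[Si](C)(C)C | intermediate
10 | 1,5-bis(benzyloxy)-3-methoxy-2-methyl-4-(prop-2-yn-1-yl)benzene | COc1c(C)c(OCc2ccccc2)cc(OCc2ccccc2)c1CC#C | intermediate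
11 | lithium acetylide of 10 | COc1c(C)c(OCc2ccccc2)cc(OCc2ccccc2)c1CC#C[Li] | intermediate
12 | lithium ynolate from 11 | COc1c(C)c(OCc2ccccc2)cc(OCc2ccccc2)c1CC#CO[Li] | intermediate
13 | ({3-[4,6-bis(benzyloxy)-2-methoxy-3-methylphenyl]prop-1-yn-1-yl}oxy)tri(propan-2-yl)silane | COc1c(C)c(OCc2ccccc2)cc(OCc2ccccc2)c1CC#CO[Si](C(C)C)(C(C)C)C(C)C | intermediate
14 | 2-{[4,6-bis(benzyloxy)-2-methoxy-3-methylphenyl]methyl}-3-{[tri(propan-2-yl)silyl]oxy}cyclobut-2-en-1-one | COc1c(C)c(OCc2ccccc2)cc(OCc2ccccc2)c1CC1=C(O[Si](C(C)C)(C(C)C)C(C)C)CC1=O | intermediate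
15 | 2-{[4,6-bis(benzyloxy)-2-methoxy-3-methylphenyl]methyl}-3-hydroxycyclobut-2-en-1-one | COc1c(C)c(OCc2ccccc2)cc(OCc2ccccc2)c1CC1=C(O)CC1=O | intermediate
16 | 3-(benzyloxy)-2-{[4,6-bis(benzyloxy)-2-methoxy-3-methylphenyl]methyl}cyclobut-2-en-1-one | COc1c(C)c(OCc2ccccc2)cc(OCc2ccccc2)c1CC1=C(OCc2ccccc2)CC1=O | intermediate
17 | 2,6-dihydroxy-4-methoxy-3-methylbenzaldehyde | COc1cc(O)c(C=O)c(O)c1C | intermediate
18 | 2,6-bis(benzyloxy)-4-methoxy-3-methylbenzaldehyde | COc1cc(OCc2ccccc2)c(C=O)c(OCc2ccccc2)c1C | intermediate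
19 | rac-1-[2,6-bis(benzyloxy)-4-methoxy-3-methylphenyl]-3-(trimethylsilyl)prop-2-yn-1-ol | COc1cc(OCc2ccccc2)c(C(O)C#C[Si](C)(C)C)c(OCc2ccccc2)c1C | intermediate
20 | {3-[2,6-bis(benzyloxy)-4-methoxy-3-methylphenyl]prop-1-yn-1-yl}trimethylsilane | COc1cc(OCc2ccccc2)c(CC#C[Si](C)(C)C)c(OCc2ccccc2)c1C | intermediate
21 | 1,3-bis(benzyloxy)-5-methoxy-4-methyl-2-(prop-2-yn-1-yl)benzene | COc1cc(OCc2ccccc2)c(CC#C)c(OCc2ccccc2)c1C | intermediate
22 | lithium acetylide of 21 | COc1cc(OCc2ccccc2)c(CC#C[Li])c(OCc2ccccc2)c1C | intermediate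
23 | lithium ynolate from 22 | COc1cc(OCc2ccccc2)c(CC#CO[Li])c(OCc2ccccc2)c1C | intermediate
24 | ({3-[2,6-bis(benzyloxy)-4-methoxy-3-methylphenyl]prop-1-yn-1-yl}oxy)tri(propan-2-yl)silane | COc1cc(OCc2ccccc2)c(CC#CO[Si](C(C)C)(C(C)C)C(C)C)c(OCc2ccccc2)c1C | intermediate
25 | 3-(benzyloxy)-2-{[4,6-bis(benzyloxy)-2-methoxy-3-methylphenyl]methyl}buta-1,3-dien-1-one (vinylketene) | C=C(OCc1ccccc1)C(=C=O)Cc1c(OCc2ccccc2)cc(OCc2ccccc2)c(C)c1OC | intermediate
26 | rac-4-[1-(benzyloxy)ethenyl]-2-(ring A arylmethyl)-4-(ring C arylmethyl)-3-{[tri(propan-2-yl)silyl]oxy}cyclobut-2-en-1-one | O=C1C(Cc2c(OCc3ccccc3)c(C)c(OC)cc2OCc2ccccc2)=C(O[Si](C(C)C)(C(C)C)C(C)C)C1(Cc1c(OCc2ccccc2)cc(OCc2ccccc2)c(C)c1OC)C(=C)OCc1ccccc1 | intermediate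
27 | (3E)-5-(benzyloxy)-2-(ring A arylmethyl)-4-(ring C arylmethyl)-3-{[tri(propan-2-yl)silyl]oxy}hexa-1,3,5-trien-1-one (ketene carbon and vinyl group cis) | O=C=C(Cc1c(OCc2ccccc2)c(C)c(OC)cc1OCc1ccccc1)/C(O[Si](C(C)C)(C(C)C)C(C)C)=C(\C(=C)OCc1ccccc1)Cc1c(OCc2ccccc2)cc(OCc2ccccc2)c(C)c1OC | intermediate
28 | 5-(benzyloxy)-2-(ring A arylmethyl)-4-(ring C arylmethyl)-3-{[tri(propan-2-yl)silyl]oxy}cyclohexa-2,4-dien-1-one | O=C1CC(OCc2ccccc2)=C(Cc2c(OCc3ccccc3)cc(OCc3ccccc3)c(C)c2OC)C(O[Si](C(C)C)(C(C)C)C(C)C)=C1Cc1c(OCc2ccccc2)c(C)c(OC)cc1OCc1ccccc1 | intermediate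
29 | 5-(benzyloxy)-4-{[4,6-bis(benzyloxy)-2-methoxy-3-methylphenyl]methyl}-2-{[2,6-bis(benzyloxy)-4-methoxy-3-methylphenyl]methyl}-3-{[tri(propan-2-yl)silyl]oxy}phenol | Oc1cc(OCc2ccccc2)c(Cc2c(OCc3ccccc3)cc(OCc3ccccc3)c(C)c2OC)c(O[Si](C(C)C)(C(C)C)C(C)C)c1Cc1c(OCc2ccccc2)c(C)c(OC)cc1OCc1ccccc1 | intermediate
30 | O-benzyl ether of 29 (ring B: two OBn, one OSi(i-Pr)3) | C(Oc1cc(OCc2ccccc2)c(Cc2c(OCc3ccccc3)cc(OCc3ccccc3)c(C)c2OC)c(O[Si](C(C)C)(C(C)C)C(C)C)c1Cc1c(OCc2ccccc2)c(C)c(OC)cc1OCc1ccccc1)c1ccccc1 | intermediate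
31 | 1,3,5-tris(benzyloxy)-2-{[2,6-bis(benzyloxy)-4-methoxy-3-methylphenyl]methyl}-4-{[4,6-bis(benzyloxy)-2-methoxy-3-methylphenyl]methyl}benzene | C(Oc1cc(OCc2ccccc2)c(Cc2c(OCc3ccccc3)cc(OCc3ccccc3)c(C)c2OC)c(OCc2ccccc2)c1Cc1c(OCc2ccccc2)c(C)c(OC)cc1OCc1ccccc1)c1ccccc1 | intermediate
32 | 1-[2,4,6-tris(benzyloxy)-3-{[2,6-bis(benzyloxy)-3-butanoyl-4-methoxy-5-methylphenyl]methyl}-5-{[4,6-bis(benzyloxy)-5-butanoyl-2-methoxy-3-methylphenyl]methyl}phenyl]butan-1-one | CCCC(=O)c1c(OCc2ccccc2)c(Cc2c(OCc3ccccc3)c(C)c(OC)c(C(=O)CCC)c2OCc2ccccc2)c(OCc2ccccc2)c(Cc2c(OCc3ccccc3)c(C(=O)CCC)c(OCc3ccccc3)c(C)c2OC)c1OCc1ccccc1 | intermediate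
33 | CNP0171986.0 | CCCC(=O)c1c(O)c(Cc2c(O)c(C)c(OC)c(C(=O)CCC)c2O)c(O)c(Cc2c(O)c(C(=O)CCC)c(O)c(C)c2OC)c1O | target

**Step count**

Total: 19 steps. Longest linear sequence: 13 steps (steps 1–9, then 16–19).

**Steps most likely to fail**

1. Step 16. The donor-stabilised 3-benzyloxycyclobutenone may open only slowly, so thermal 1,3-shift of silicon in the siloxyalkyne and oligomerisation of the vinylketene could compete, and the two ortho,ortho'-disubstituted benzyl groups may retard the [2+2]. The fallback builds ring B's substitution by Friedel–Crafts benzylation instead. It sets out from aldehydes 6 and 18: NaBH4 (MeOH/THF, 0 °C) should reduce 6 to [4,6-bis(benzyloxy)-2-methoxy-3-methylphenyl]methanol F1 and 18 to [2,6-bis(benzyloxy)-4-methoxy-3-methylphenyl]methanol F2. Purchased 1,3,5-tris(benzyloxy)benzene (3 equiv) is then benzylated with slowly added F1 under Sc(OTf)3 catalysis (CH2Cl2, 0 °C) to the mono-adduct 1,3,5-tris(benzyloxy)-2-{[4,6-bis(benzyloxy)-2-methoxy-3-methylphenyl]methyl}benzene F3. F3 has two equivalent free ring positions and is benzylated in the same way with F2; the route is rejoined at compound 31.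

2. Step 18. The acylium may attack ipso at the bridge-bearing carbons and expel a trialkoxybenzyl cation (bridge scission or scrambling), and acylation at the CH flanked by two benzyloxy groups may stay incomplete. The fallback sets out from 31 and replaces electrophilic acylation by halogen–metal exchange. NBS (3 equiv, CH2Cl2/MeCN, −20 °C, dark) should brominate the one free CH of each ring to give the tribromide of 31 F4. Triple bromine–lithium exchange (t-BuLi, THF, −78 °C) and quenching with N-methoxy-N-methylbutanamide should give the triketone; the route is rejoined at compound 32.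

3. Step 8. Ketene dimerisation and O-acylation of the enol product by excess ketene may outrun the cycloaddition, and the siloxyalkyne may be protodesilylated first. The fallback sets out from 13 and uses a ketene that cannot dimerise in this way. Dichloroketene (Cl3CCOCl, Zn dust, Et2O/DME, rt) should add to 13 with the same regiochemistry to give 4,4-dichloro-2-{[4,6-bis(benzyloxy)-2-methoxy-3-methylphenyl]methyl}-3-{[tri(propan-2-yl)silyl]oxy}cyclobut-2-en-1-one F5. Reductive dechlorination (Zn, AcOH, TMEDA, EtOH, rt) should then give the siloxycyclobutenone; the route is rejoined at compound 14, which the buffered fluoride of step 8 converts into 15.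

**Further compounds**

F1 | step 16 | [4,6-bis(benzyloxy)-2-methoxy-3-methylphenyl]methanol | COc1c(C)c(OCc2ccccc2)cc(OCc2ccccc2)c1CO
F2 | step 16 | [2,6-bis(benzyloxy)-4-methoxy-3-methylphenyl]methanol | COc1cc(OCc2ccccc2)c(CO)c(OCc2ccccc2)c1C
F3 | step 16 | 1,3,5-tris(benzyloxy)-2-{[4,6-bis(benzyloxy)-2-methoxy-3-methylphenyl]methyl}benzene | COc1c(C)c(OCc2ccccc2)cc(OCc2ccccc2)c1Cc1c(OCc2ccccc2)cc(OCc2ccccc2)cc1OCc1ccccc1
F4 | step 18 | tribromide of 31 (one Br at the free CH of each of rings A, B and C) | Brc1c(OCc2ccccc2)c(Cc2c(OCc3ccccc3)c(C)c(OC)c(Br)c2OCc2ccccc2)c(OCc2ccccc2)c(Cc2c(OCc3ccccc3)c(Br)c(OCc3ccccc3)c(C)c2OC)c1OCc1ccccc1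
F5 | step 8 | 4,4-dichloro-2-{[4,6-bis(benzyloxy)-2-methoxy-3-methylphenyl]methyl}-3-{[tri(propan-2-yl)silyl]oxy}cyclobut-2-en-1-one | COc1c(C)c(OCc2ccccc2)cc(OCc2ccccc2)c1CC1=C(O[Si](C(C)C)(C(C)C)C(C)C)C(Cl)(Cl)C1=O
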